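**Plan**

- Retrosynthesis: with O5, O7 and O3' carried as triisopropylsilyl (TIPS) ethers, ring C is opened at the C2–C3 bond to give a ring-A diazomethyl ketone whose O1 bears the ring-B benzyl group. The diazo carbon is traced back to an acetyl methyl, the O1–C2 ether bond is cut to a phenol and a benzylic alcohol, and the O4'–prenyl bond leads back to 3,4-dihydroxybenzaldehyde.
- Forward: ring B is prepared (O4' prenylation, O3' silylation, reduction), ring A is bis-silylated, and the two arenes are joined at O1–C2 by Mitsunobu etherification. The acetyl group is converted to the diazo ketone, ring C closes last by C2–C3 bond formation, and buffered fluoride frees the three phenols.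
- Enabling feature: C2 is a benzylic carbon bound to O1. In the open precursor it is the CH2 of an aryl benzyl ether ortho to the C4 acyl group on ring A, so its C–H bonds are activated by both O1 and ring B and lie within reach of a carbene at C3 through a six-membered transition state.
- Stereochemistry: C2 is the only stereocentre. It is created in the ring closure, where a chiral dirhodium carboxylate selects one of the two enantiotopic benzylic hydrogens; the final deprotection is buffered so that ring C cannot open.

Key step: step 7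

Assumption: the sense of induction of Rh2(PTTL)4 at C2 cannot be predicted with certainty for a diazomethyl ketone; the route is written for the antipode that gives (2S).

**Route**

Step 1
Reactants: 1 3,4-dihydroxybenzaldehyde; 2 prenyl bromide
Product: 3 3-hydroxy-4-(3-methylbut-2-enyloxy)benzaldehyde
Conditions: 2 (1.05 equiv), NaHCO3 (1.5 equiv), DMF, 40 °C
Reagents that add atoms: prenyl bromide (compound 2), CC(C)=CCBr
Why: Williamson etherification under weak-base control, in which the 4-hydroxyl (para to the formyl group) is the more acidic phenol and is the one alkylated by the allylic bromide, leaving O3 free.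

Step 2
Reactants: 3 3-hydroxy-4-(3-methylbut-2-enyloxy)benzaldehyde
Product: 4 4-(3-methylbut-2-enyloxy)-3-(triisopropylsilyloxy)benzaldehyde
Conditions: TIPSCl (1.2 equiv), imidazole (2.5 equiv), DMF, rt
Reagents that add atoms: triisopropylsilyl chloride, CC(C)[Si](Cl)(C(C)C)C(C)C
Why: Imidazole-promoted silylation of a phenol, giving a TIPS ether that should survive hydride, Mitsunobu, amide-base and carbene conditions and is later removed by fluoride without acid.

Step 3
Reactants: 4 4-(3-methylbut-2-enyloxy)-3-(triisopropylsilyloxy)benzaldehyde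
Product: 5 [4-(3-methylbut-2-enyloxy)-3-(triisopropylsilyloxy)phenyl]methanol
Conditions: NaBH4 (1 equiv), MeOH, 0 °C
Reagents that add atoms: none
Why: Chemoselective borohydride reduction of an aryl aldehyde to the benzylic alcohol, which should touch neither the aryl silyl ether nor the prenyl double bond.

Step 4
Reactants: 6 2',4',6'-trihydroxyacetophenone (dried)
Product: 7 1-[2-hydroxy-4,6-bis(triisopropylsilyloxy)phenyl]ethanone
Conditions: TIPSCl (2.2 equiv), imidazole (5 equiv), DMF, 0 °C to rt
Reagents that add atoms: triisopropylsilyl chloride, CC(C)[Si](Cl)(C(C)C)C(C)C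
Why: Phenol silylation in which the 4'-hydroxyl and one of the two equivalent ortho hydroxyls react, while the last hydroxyl, hydrogen-bonded to the carbonyl and flanked by the acetyl group, should resist the bulky chlorosilane, as in the usual 2,4-diprotection of this acetophenone.

Step 5
Reactants: 7 1-[2-hydroxy-4,6-bis(triisopropylsilyloxy)phenyl]ethanone; 5 [4-(3-methylbut-2-enyloxy)-3-(triisopropylsilyloxy)phenyl]methanol
Product: 8 1-{2-[4-(3-methylbut-2-enyloxy)-3-(triisopropylsilyloxy)benzyloxy]-4,6-bis(triisopropylsilyloxy)phenyl}ethanone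
Conditions: PPh3 (1.3 equiv), DIAD (1.3 equiv), THF, 0 °C to rt
Reagents that add atoms: none
Why: Mitsunobu etherification, in which the chelated phenol is acidic enough to protonate the betaine and displaces the primary benzylic oxyphosphonium group under neutral conditions that leave the three aryl silyl ethers intact, forming the O1–C2 bond.

Step 6
Reactants: 8 1-{2-[4-(3-methylbut-2-enyloxy)-3-(triisopropylsilyloxy)benzyloxy]-4,6-bis(triisopropylsilyloxy)phenyl}ethanone
Product: 10 2-diazo-1-{2-[4-(3-methylbut-2-enyloxy)-3-(triisopropylsilyloxy)benzyloxy]-4,6-bis(triisopropylsilyloxy)phenyl}ethanone, via trifluoroacetyl ketone 9 (not isolated)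
Conditions: LiN(SiMe3)2 (1.1 equiv), THF, −78 °C; CF3CO2CH2CF3 (1.2 equiv), −78 °C; cold 1 M HCl work-up; then crude 9, MsN3 (1.5 equiv), Et3N (1.5 equiv), H2O (1 equiv), MeCN, rt
Reagents that add atoms: methanesulfonyl azide, CS(=O)(=O)N=[N+]=[N-] (both diazo nitrogens of 10); 2,2,2-trifluoroethyl trifluoroacetate, O=C(OCC(F)(F)F)C(F)(F)F (the trifluoroacetyl group of 9 only, lost again before 10)
Why: Detrifluoroacetylative Regitz-type diazo transfer, in which the lithium enolate of the only enolisable position is trifluoroacetylated (Claisen-type) and the activated methylene then accepts the diazo group with loss of the trifluoroacetyl unit as an N-acylsulfonamide, a sequence established for aryl methyl ketones that do not undergo direct diazo transfer.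

Step 7
Reactants: 10 2-diazo-1-{2-[4-(3-methylbut-2-enyloxy)-3-(triisopropylsilyloxy)benzyloxy]-4,6-bis(triisopropylsilyloxy)phenyl}ethanone
Product: 11 (2S)-5,7-bis(triisopropylsilyloxy)-2-[4-(3-methylbut-2-enyloxy)-3-(triisopropylsilyloxy)phenyl]chroman-4-one
Conditions: Rh2(PTTL)4 (dirhodium tetrakis[N-phthaloyl-tert-leucinate], 2 mol %; ligand antipode chosen for (2S)-11), CH2Cl2, 0 °C, 10 added over 2 h (final 0.01 M)
Reagents that add atoms: none
Why: The divalent-rhodium dimer takes up the diazo carbon of 10 with loss of N2 to give an electrophilic rhodium carbene at C3, which inserts into a benzylic C–H bond of the OCH2Ar group through a concerted, hydride-transfer-like three-centre transition state. The closest known reaction type is the dirhodium-carboxylate-catalysed cyclisation of 2-alkoxyaryl diazo ketones to chroman-4-ones by C–H insertion next to the ether oxygen, including versions with chiral carboxylate ligands. Ring C closes by C2–C3 bond formation as a 1,6-insertion through a six-membered cyclic array of C3, C4, C4a, C8a, O1 and C2; no five-membered alternative exists because the atom at that distance is O1. C2 is the only new stereocentre, and its configuration is decided by the phthalimido-tert-leucinate ligands, which differentiate the two enantiotopic hydrogens on C2. The step needs insertion to outrun attack of the carbene on O1 (oxonium ylide, then benzyl shift to a benzofuranone), on the silyl ether oxygen at C5, on the prenyl double bond and on a second molecule of 10. The double activation of the benzylic C–H bond by O1 and the electron-rich ring B, the bulk and weak donor character of the TIPS ether (which also offers no C–H bond at insertion distance), the remoteness of the alkene and slow addition at high dilution are relied on for this.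

Step 8
Reactants: 11 (2S)-5,7-bis(triisopropylsilyloxy)-2-[4-(3-methylbut-2-enyloxy)-3-(triisopropylsilyloxy)phenyl]chroman-4-one
Product: 12 monotesone A, (2S)-5,7-dihydroxy-2-[3-hydroxy-4-(3-methylbut-2-enyloxy)phenyl]chroman-4-one
Conditions: Bu4NF (3.6 equiv), AcOH (3.6 equiv), THF, 0 °C
Reagents that add atoms: none
Why: Fluoride cleavage of the three aryl silyl ethers, with acetic acid buffering so that no free phenoxide can open ring C by retro-oxa-Michael reaction (which would scramble C2) and so that the acid-sensitive prenyl ether sees no strong acid.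

**Compound list**

1 | 3,4-dihydroxybenzaldehyde | O=Cc1ccc(O)c(O)c1 | starting material
2 | prenyl bromide (1-bromo-3-methylbut-2-ene) | CC(C)=CCBr | starting material
3 | 3-hydroxy-4-(3-methylbut-2-enyloxy)benzaldehyde | O=Cc1ccc(OCC=C(C)C)c(O)c1 | intermediate
4 | 4-(3-methylbut-2-enyloxy)-3-(triisopropylsilyloxy)benzaldehyde | O=Cc1ccc(OCC=C(C)C)c(O[Si](C(C)C)(C(C)C)C(C)C)c1 | intermediate
5 | [4-(3-methylbut-2-enyloxy)-3-(triisopropylsilyloxy)phenyl]methanol | OCc1ccc(OCC=C(C)C)c(O[Si](C(C)C)(C(C)C)C(C)C)c1 | intermediate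
6 | 2',4',6'-trihydroxyacetophenone | CC(=O)c1c(O)cc(O)cc1O | starting material
7 | 1-[2-hydroxy-4,6-bis(triisopropylsilyloxy)phenyl]ethanone | CC(=O)c1c(O)cc(O[Si](C(C)C)(C(C)C)C(C)C)cc1O[Si](C(C)C)(C(C)C)C(C)C | intermediate
8 | 1-{2-[4-(3-methylbut-2-enyloxy)-3-(triisopropylsilyloxy)benzyloxy]-4,6-bis(triisopropylsilyloxy)phenyl}ethanone | CC(=O)c1c(OCc2ccc(OCC=C(C)C)c(O[Si](C(C)C)(C(C)C)C(C)C)c2)cc(O[Si](C(C)C)(C(C)C)C(C)C)cc1O[Si](C(C)C)(C(C)C)C(C)C | intermediate
9 | 4,4,4-trifluoro-1-{2-[4-(3-methylbut-2-enyloxy)-3-(triisopropylsilyloxy)benzyloxy]-4,6-bis(triisopropylsilyloxy)phenyl}butane-1,3-dione (enolised in solution) | O=C(CC(=O)C(F)(F)F)c1c(OCc2ccc(OCC=C(C)C)c(O[Si](C(C)C)(C(C)C)C(C)C)c2)cc(O[Si](C(C)C)(C(C)C)C(C)C)cc1O[Si](C(C)C)(C(C)C)C(C)C | intermediate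
10 | 2-diazo-1-{2-[4-(3-methylbut-2-enyloxy)-3-(triisopropylsilyloxy)benzyloxy]-4,6-bis(triisopropylsilyloxy)phenyl}ethanone | [N-]=[N+]=CC(=O)c1c(OCc2ccc(OCC=C(C)C)c(O[Si](C(C)C)(C(C)C)C(C)C)c2)cc(O[Si](C(C)C)(C(C)C)C(C)C)cc1O[Si](C(C)C)(C(C)C)C(C)C | intermediate
11 | (2S)-5,7-bis(triisopropylsilyloxy)-2-[4-(3-methylbut-2-enyloxy)-3-(triisopropylsilyloxy)phenyl]chroman-4-one | CC(C)=CCOc1ccc([C@@H]2CC(=O)c3c(O[Si](C(C)C)(C(C)C)C(C)C)cc(O[Si](C(C)C)(C(C)C)C(C)C)cc3O2)cc1O[Si](C(C)C)(C(C)C)C(C)C | intermediate
12 | monotesone A, (2S)-5,7-dihydroxy-2-[3-hydroxy-4-(3-methylbut-2-enyloxy)phenyl]chroman-4-one | CC(C)=CCOc1ccc([C@@H]2CC(=O)c3c(O)cc(O)cc3O2)cc1O | target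

**Count**

Total step count: 8.
Longest linear sequence: 7 steps (steps 1, 2, 3, 5, 6, 7, 8 from 3,4-dihydroxybenzaldehyde); the ring-A branch contributes step 4.

**Steps most likely to fail**

1. Step 7. The chiral carboxylate may discriminate poorly between the two enantiotopic hydrogens on C2, because a carbene from a diazomethyl ketone is very reactive and its transition state is early. The carbene may also be diverted to O1, followed by benzyl migration. The fallback avoids the carbene and sets out from 7 and 4. Double deprotonation of 7 with LiN(SiMe3)2 (2.2 equiv, THF, −78 °C) and aldol addition to aldehyde 4 should give racemic 3-hydroxy-1-[2-hydroxy-4,6-bis(triisopropylsilyloxy)phenyl]-3-[4-(3-methylbut-2-enyloxy)-3-(triisopropylsilyloxy)phenyl]propan-1-one F1. Intramolecular Mitsunobu etherification (PPh3, DIAD, THF, 0 °C) would then close ring C at O1–C2 to the racemic tris-silylated flavanone F2. Kinetic resolution by asymmetric transfer hydrogenation (Cp*RhCl(TsDPEN), the enantiomer that reduces the (2R)-ketone faster, HCO2H/Et3N, EtOAc) should convert the unwanted antipode into the cis-(2R,4R)-flavan-4-ol F3, which is separable by chromatography from the unreacted (2S)-ketone. That ketone is 11, where the route is rejoined; at most half of the material can be recovered this way. The same resolution could also raise the enantiomeric purity of 11 obtained from step 7.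

2. Step 6. Under LiN(SiMe3)2 the ortho silyl group may migrate from the phenolic oxygen to the enolate oxygen, or the hindered enolate may be C-acylated sluggishly. The fallback sets out from 8 and needs no lithium enolate. Soft enolisation (TMSOTf, Et3N, CH2Cl2, 0 °C) should give the trimethylsilyl enol ether F4, and NBS in THF at −78 °C the bromomethyl ketone F5. Treatment with N,N'-ditosylhydrazine and DBU (THF, 0 °C) would alkylate the hydrazine to the N-(2-aryl-2-oxoethyl)-N,N'-ditosylhydrazine F6 (not isolated), which loses two sulfinate groups under the same base to give 10, where the route is rejoined.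

3. Step 5. The chelated, flanked phenol may react slowly, so that the activated electron-rich benzylic alcohol is consumed by alkylating the reduced azodicarboxylate or by ionisation. The fallback sets out from 5. Appel bromination (CBr4, PPh3, CH2Cl2, 0 °C) should give 4-(bromomethyl)-1-(3-methylbut-2-enyloxy)-2-(triisopropylsilyloxy)benzene F7, used crude. Williamson-type alkylation of phenol 7 with F7 and Ag2O in CH2Cl2 at rt, under conditions mild towards aryl silyl ethers, would deliver 8, where the route is rejoined.

**Further compounds**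

F1 | step 7 | racemic 3-hydroxy-1-[2-hydroxy-4,6-bis(triisopropylsilyloxy)phenyl]-3-[4-(3-methylbut-2-enyloxy)-3-(triisopropylsilyloxy)phenyl]propan-1-one | CC(C)=CCOc1ccc(C(O)CC(=O)c2c(O)cc(O[Si](C(C)C)(C(C)C)C(C)C)cc2O[Si](C(C)C)(C(C)C)C(C)C)cc1O[Si](C(C)C)(C(C)C)C(C)C
F2 | step 7 | racemic 5,7-bis(triisopropylsilyloxy)-2-[4-(3-methylbut-2-enyloxy)-3-(triisopropylsilyloxy)phenyl]chroman-4-one | CC(C)=CCOc1ccc(C2CC(=O)c3c(O[Si](C(C)C)(C(C)C)C(C)C)cc(O[Si](C(C)C)(C(C)C)C(C)C)cc3O2)cc1O[Si](C(C)C)(C(C)C)C(C)C
F3 | step 7 | (2R,4R)-5,7-bis(triisopropylsilyloxy)-2-[4-(3-methylbut-2-enyloxy)-3-(triisopropylsilyloxy)phenyl]chroman-4-ol (2,4-cis) | CC(C)=CCOc1ccc([C@H]2C[C@@H](O)c3c(O[Si](C(C)C)(C(C)C)C(C)C)cc(O[Si](C(C)C)(C(C)C)C(C)C)cc3O2)cc1O[Si](C(C)C)(C(C)C)C(C)C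
F4 | step 6 | trimethylsilyl enol ether of 8, 1-{2-[4-(3-methylbut-2-enyloxy)-3-(triisopropylsilyloxy)benzyloxy]-4,6-bis(triisopropylsilyloxy)phenyl}-1-(trimethylsilyloxy)ethene | C=C(O[Si](C)(C)C)c1c(OCc2ccc(OCC=C(C)C)c(O[Si](C(C)C)(C(C)C)C(C)C)c2)cc(O[Si](C(C)C)(C(C)C)C(C)C)cc1O[Si](C(C)C)(C(C)C)C(C)C
F5 | step 6 | 2-bromo-1-{2-[4-(3-methylbut-2-enyloxy)-3-(triisopropylsilyloxy)benzyloxy]-4,6-bis(triisopropylsilyloxy)phenyl}ethanone | BrCC(=O)c1c(OCc2ccc(OCC=C(C)C)c(O[Si](C(C)C)(C(C)C)C(C)C)c2)cc(O[Si](C(C)C)(C(C)C)C(C)C)cc1O[Si](C(C)C)(C(C)C)C(C)C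
F6 | step 6 | N-(2-aryl-2-oxoethyl)-N,N'-ditosylhydrazine derived from F5 | Cc1ccc(cc1)S(=O)(=O)NN(CC(=O)c1c(OCc2ccc(OCC=C(C)C)c(O[Si](C(C)C)(C(C)C)C(C)C)c2)cc(O[Si](C(C)C)(C(C)C)C(C)C)cc1O[Si](C(C)C)(C(C)C)C(C)C)S(=O)(=O)c1ccc(C)cc1
F7 | step 5 | 4-(bromomethyl)-1-(3-methylbut-2-enyloxy)-2-(triisopropylsilyloxy)benzene | BrCc1ccc(OCC=C(C)C)c(O[Si](C(C)C)(C(C)C)C(C)C)c1
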